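All runs were computed for an exercise; noise was put on by code.

Grey is a stirred tank with a mean residence time of 12.5 h, and red is a closed flask on the same charge of D, so I ask what would have to be true for grey to lose to red.

| flask | D | remark | time |
|---|---|---|---|
| maple | 0.020 M | run made earlier |  |
| birch | 0.010 M | run made earlier |  |
| cedar | 0.015 M | run made earlier |  |
| teal | 0.020 M | one stirred flow tank at steady state, fed with the mixture as stated, mean residence time 2.5 h |  |
| grey | 0.020 M | one stirred flow tank at steady state, fed with the mixture as stated, mean residence time 12.5 h |  |
| red | 0.020 M | everything together in a closed stirred flask, run for 2.5 h | 2.5 h |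

- maple (time / h: Z / %, D / %): 0.333: 15.8, 53.9; 0.833: 28.5, 24.8; 1.50: 34.2, 8.7; 2.50: 37.6, 1.9
- birch (time / h: Z / %, D / %): 0.333: 16.7, 57.7; 0.833: 29.1, 26.2; 1.50: 38.2, 10.1; 2.50: 40.3, 2.2
- cedar (time / h: Z / %, D / %): 0.667: 25.6, 32.9; 1.33: 33.9, 11.8; 2.00: 38.0, 4.5; 2.50: 40.2, 2.9

(readings scatter by 0.5 percentage points)

- the set-up with the highest amount of Z at the outlet or at the end, in percent of the D put in ("none" if the first two lie within 2 percentage points) (teal / grey / red / none)
- amount of Z at the outlet or at the end, in percent of the D put in, teal
- amount of Z at the outlet or at the end, in percent of the D put in, grey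
- amount of Z at the outlet or at the end, in percent of the D put in, red

- the stated concentrations are those of everything mixed, before any reaction; amounts are the same in each set-up
- the earlier runs were made in a closed, stirred flask

Dividing the rate of Z formation by the rate of D loss removes time and leaves the differential selectivity, Z gained per D lost, read against [D]. A stirred tank at steady state works at its outlet [D], so I reckon its Z as the selectivity there times its conversion. Red repeats maple's charge and time, so I take maple's last reading, 37.6%, for red. Birch's D falls to 2.2% in 2.50 h, an apparent first-order constant of 1.53 /h. With it, I reckon that grey leaves 4.98% of its D unreacted, at [D] = 9.96 × 10⁻⁴ M.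

By this reckoning grey falls behind red if its outlet selectivity lies below 0.396, red's Z divided by grey's conversion. I call this the break-even selectivity. Birch between 0.833 h and 2.50 h passes from 0.00262 M to 2.20 × 10⁻⁴ M, a stretch that spans grey's reckoned [D], and over that stretch as a whole its Z gained per D lost reads 0.467, each reading carrying a scatter of 0.5 percentage points. That reading stands above the break-even value by 0.0710, so I put grey ahead, at 44.4% by my own reckoning.

The forecast names grey as best, with 42.5% for grey, 37.9% for red and 33.9% for teal, saying that “a long-residence tank keeps D low”. Its grey figure lies below mine.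

The simulation gives grey as best, with 42.8% against 37.8% for red and 33.5% for teal.

    2 D → X (k = 13.0 /M/h)
    Q → E (k = 0.0241 /h)
    D → Q (k = 0.770 /h)
    D → L (k = 0.0248 /h)
    E ⇌ J (K = 13.0, k = 0.644 /h)
    L → Z (k = 0.329 /h)
    E → G (k = 0.519 /h)
    D → Z (k = 0.640 /h)

Grey's outlet holds 5.19% of the charge as D, so its Z per D lost is 0.451, above the break-even 0.396. Teal's [D] of 0.00412 M means a conversion of 79.4%, so with maple's reading standing for red, teal needs a Z per D lost of 0.474 to match red. Teal reaches 0.422 and ends 4.3 points below red.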